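**Retrosynthetic overview**
1. Target 13 is two identical C15 flavan-3,4-diol units minus one H2O. Adding the water back and tying the two 7-OH groups with a hydrogenolysable m-xylylene strap gives the C2-symmetric bis(flavan-3,4-diol) 10.
2. The C4(upper)–C6(lower) bond comes from a transannular Friedel–Crafts closure inside the strapped dimer (14-membered ring), with the lower cis-diol held as a phenylboronate.
3. Both O1–C2 bonds come from a double 6-endo phenol/oxirane opening of the strapped bis(anti-epoxy alcohol) 9. This runs in the same flask as line 2.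
4. 9 is built two-directionally: double reduction, double Juliá–Colonna epoxidation and double Claisen–Schmidt condensation of strapped bis-acetophenone 4 (from 1 and 2) with aldehyde 5.
5. Ring order: pyran rings C and F form together, then the dioxaborolane, then the macrocycle. Strap, boronate and benzyl groups all leave in the last step.

Assumption: the SMILES is read with the upper unit (rings A/B/C) 2R,3S,4R (2,3-trans-3,4-trans) and the lower unit (rings D/E/F) 2R,3S,4S (2,3-trans-3,4-cis). The strap length was chosen from a simple geometric model (O7···O7 about 6.5–7.4 Å in the product).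

**Step 1**
Reactants: 1 2,4-dihydroxyacetophenone (2 equiv); 2 1,3-bis(bromomethyl)benzene (1 equiv)
Product: 4 1,3-bis{[4-acetyl-3-(allyloxy)phenoxy]methyl}benzene, via strapped bis-phenol 3 (not isolated)
Conditions: K2CO3 (2.2 equiv), DMF, 40 °C, 6 h; then allyl bromide (3 equiv), K2CO3 (3 equiv), 70 °C, 12 h
Reagents that add atoms: allyl bromide, C=CCBr
Why: Two Williamson etherifications in one flask: the 4-OH is the only acidic, unchelated phenol of 1, so the dibromide straps two molecules there first, and the hydrogen-bonded 2-OH is alkylated only afterwards by excess allyl bromide at higher temperature; no stereocentre is formed.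

**Step 2**
Reactants: 4 1,3-bis{[4-acetyl-3-(allyloxy)phenoxy]methyl}benzene; 5 3,4-bis(benzyloxy)benzaldehyde (2.2 equiv)
Product: 6 strapped bis-(E)-chalcone
Conditions: KOH (50% aq), EtOH–THF 1:1, 25 °C, 36 h
Reagents that add atoms: none
Why: Double Claisen–Schmidt aldol condensation of the two methyl ketones with the non-enolisable aldehyde, with E1cB loss of water giving only the conjugated E-enones; allyl, benzyl and strap ethers are inert to KOH.

**Step 3**
Reactants: 6 strapped bis-(E)-chalcone
Product: 7 strapped bis[(2R,3S)-trans-epoxy ketone]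
Conditions: poly-L-leucine, urea·H2O2 (3 equiv), DBU (3 equiv), THF, 25 °C, 24–48 h
Reagents that add atoms: hydrogen peroxide (as its urea adduct), OO
Why: Juliá–Colonna epoxidation (Weitz–Scheffer hydroperoxide addition inside the poly-L-leucine helix) gives the (2R,3S)-trans-epoxy ketone at each enone, which fixes C3 and (after the later inversion) C2 of both flavan units; running it twice in one molecule turns the minor sense into a separable meso diastereomer (Horeau amplification), and the nucleophilic oxidant ignores the isolated allyl double bonds.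

**Step 4**
Reactants: 7 strapped bis[(2R,3S)-trans-epoxy ketone]
Product: 8 strapped bis[(1S,2S,3S)-anti-epoxy alcohol] bis-allyl ether
Conditions: Zn(BH4)2 (0.15 M stock in Et2O, 1.5 equiv), Et2O–THF, −20 → 0 °C, 1 h; H2O
Reagents that add atoms: none
Why: Chelation-controlled hydride reduction: divalent zinc bridges the carbonyl and oxirane oxygens and hydride enters from the side of the oxirane C–H, giving the anti (erythro) epoxy alcohol at both ends, which is the configuration that becomes the 4β-OH (3,4-cis); oxiranes and allyl ethers survive at 0 °C.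

**Step 5 (key step)**
Reactants: 8 strapped bis[(1S,2S,3S)-anti-epoxy alcohol] bis-allyl ether
Product: 12 strapped macrocyclic dimer 3,4-O-phenylboronate (O7 of ring A bridged to O7 of ring D by m-xylylene), via free bis-phenol 9 (not isolated), via strapped bis-diol 10 (not isolated), via mono-boronate 11 (not isolated)
Conditions: Pd(PPh3)4 (3 mol %), morpholine (3 equiv), CH2Cl2, 25 °C, 1 h; then dilute to 1 mM with CH2Cl2–(CF3)2CHOH 4:1, PhB(OH)2 (1.05 equiv), TsOH·H2O (3.5 equiv, 3 of them neutralise the amine), −20 → 25 °C; pH 7 buffer wash, short silica plug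
Reagents that add atoms: phenylboronic acid, OB(O)c1ccccc1
Why: Proposed new method: zerovalent-palladium Tsuji–Trost deallylation frees both phenols, and each opens its own aryl-activated oxirane 6-endo at the benzylic carbon with inversion (giving 2,3-trans and keeping the anti carbinol as the axial 4β-OH, i.e. 3,4-cis), so rings C and F close together; one equivalent of PhB(OH)2 then locks one cis-diol as a dioxaborolane whose C4–O bond can ionise only with internal return on the β face, the unmasked unit ionises to the 2,4-dialkoxybenzylic cation, and at 1 mM the strap delivers C6 of the masked unit (para to O1, ortho to O7, less hindered than C8) to the α face anti to the 3-OH, which sets the upper C4 as 3,4-trans and leaves exactly one boronate for the one remaining diol, so the sequence stops at the dimer; the closest known reaction types are acid-induced cyclisation of 2-hydroxyaryl epoxides to flavan-3-ols, 3,4-trans-selective acid-catalysed Friedel–Crafts coupling of flavan-3,4-diols with resorcinol-type arenes, transient boronate masking of cis-diols in glycosylation, and tether-directed macrocyclising Friedel–Crafts alkylation.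

**Step 6**
Reactants: 12 strapped macrocyclic dimer boronate
Product: 13 target
Conditions: H2 (1 atm), Pd(OH)2/C (20 wt %), THF–MeOH–H2O 10:10:1, 25 °C, 2 h; filter; Sephadex LH-20 (EtOH)
Reagents that add atoms: none
Why: Heterogeneous hydrogenolysis of the six aryl-O–benzylic bonds (four benzyl ethers and both ends of the strap) is much faster at neutral pH than cleavage of a secondary benzylic alcohol (as in the debenzylation of lignin-type p-hydroxybenzyl alcohols), aqueous methanol hydrolyses the boronate, and no stereocentre is touched.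

**Compound list**
1 | 2,4-dihydroxyacetophenone | CC(=O)c1ccc(O)cc1O | starting material
2 | 1,3-bis(bromomethyl)benzene | BrCc1cccc(CBr)c1 | starting material
3 | 1,3-bis[(4-acetyl-3-hydroxyphenoxy)methyl]benzene | CC(=O)c1ccc(OCc2cccc(COc3ccc(C(C)=O)c(O)c3)c2)cc1O | intermediate
4 | 1,3-bis{[4-acetyl-3-(allyloxy)phenoxy]methyl}benzene | C=CCOc1cc(OCc2cccc(COc3ccc(C(C)=O)c(OCC=C)c3)c2)ccc1C(C)=O | intermediate
5 | 3,4-bis(benzyloxy)benzaldehyde | O=Cc1ccc(OCc2ccccc2)c(OCc2ccccc2)c1 | starting material
6 | strapped bis-(E)-chalcone (2′-O-allyl, 4′-O-strap, 3,4-di-O-benzyl at each end) | C=CCOc1cc(OCc2cccc(COc3ccc(C(=O)/C=C/c4ccc(OCc5ccccc5)c(OCc5ccccc5)c4)c(OCC=C)c3)c2)ccc1C(=O)/C=C/c1ccc(OCc2ccccc2)c(OCc2ccccc2)c1 | intermediate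
7 | strapped bis[(2R,3S)-trans-2,3-epoxy-1,3-diarylpropan-1-one] | C=CCOc1cc(OCc2cccc(COc3ccc(C(=O)[C@@H]4O[C@H]4c4ccc(OCc5ccccc5)c(OCc5ccccc5)c4)c(OCC=C)c3)c2)ccc1C(=O)[C@@H]1O[C@H]1c1ccc(OCc2ccccc2)c(OCc2ccccc2)c1 | intermediate
8 | strapped bis[(1S,2S,3S)-anti-2,3-epoxy-1,3-diarylpropan-1-ol], 2′-O-allyl | C=CCOc1cc(OCc2cccc(COc3ccc([C@H](O)[C@@H]4O[C@H]4c4ccc(OCc5ccccc5)c(OCc5ccccc5)c4)c(OCC=C)c3)c2)ccc1[C@H](O)[C@@H]1O[C@H]1c1ccc(OCc2ccccc2)c(OCc2ccccc2)c1 | intermediate
9 | strapped bis[(1S,2S,3S)-anti-epoxy alcohol], free 2′-OH | Oc1cc(OCc2cccc(COc3ccc([C@H](O)[C@@H]4O[C@H]4c4ccc(OCc5ccccc5)c(OCc5ccccc5)c4)c(O)c3)c2)ccc1[C@H](O)[C@@H]1O[C@H]1c1ccc(OCc2ccccc2)c(OCc2ccccc2)c1 | intermediate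
10 | 7,7′-O-(m-xylylene)-bis[(2R,3S,4S)-3′,4′-di-O-benzylflavan-3,4-diol] (2,3-trans-3,4-cis in both units) | c1c(COc2ccc3c(c2)O[C@H](c2ccc(OCc4ccccc4)c(OCc4ccccc4)c2)[C@@H](O)[C@H]3O)cccc1COc1ccc2c(c1)O[C@H](c1ccc(OCc3ccccc3)c(OCc3ccccc3)c1)[C@@H](O)[C@H]2O | intermediate
11 | mono-3,4-O-phenylboronate of 10 | c1c(COc2ccc3c(c2)O[C@H](c2ccc(OCc4ccccc4)c(OCc4ccccc4)c2)[C@@H](O)[C@H]3O)cccc1COc1ccc2c(c1)O[C@H](c1ccc(OCc3ccccc3)c(OCc3ccccc3)c1)[C@H]3OB(c4ccccc4)O[C@H]32 | intermediate
12 | strapped 14-membered macrocyclic (4α→6) dimer, lower 3,4-cis-diol as phenylboronate | C9Oc1ccc2c(c1)O[C@H](c1ccc(OCc3ccccc3)c(OCc3ccccc3)c1)[C@@H](O)[C@@H]2c1cc2c(cc1OCc1cccc9c1)O[C@H](c1ccc(OCc3ccccc3)c(OCc3ccccc3)c1)[C@H]3OB(c4ccccc4)O[C@H]32 | intermediate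
13 | CNP0280090.4 | Oc1ccc2c(c1)O[C@H](c1ccc(O)c(O)c1)[C@@H](O)[C@@H]2c1cc2c(cc1O)O[C@H](c1ccc(O)c(O)c1)[C@@H](O)[C@H]2O | target

**Count and risks**
Total steps: 6. Longest linear sequence: 6 (one two-directional line).

Step 5 carries the highest risk. The 14-membered closure may be too slow or strained. C8 or β-face attack may compete with the wanted C6/α-face attack. The boronate mask may be too weak, and the oxiranes may suffer while morpholine is present. The fallback sets out from 8 and comes back at 12. The flask is split into isolated stages and the dynamic boronate is replaced by a covalent mask. Pd(PPh3)4/morpholine, then camphorsulfonic acid (5 mol %) in CH2Cl2 at 0 °C, gives 10, which is now isolated. 1,1′-Carbonyldiimidazole (1.0 equiv) converts one cis-diol into the mono-cyclic carbonate F1; this is statistical, and recovered 10 and bis-carbonate are recycled with K2CO3/MeOH. BF3·OEt2 in CH2Cl2 (1 mM, −40 °C) ionises only the free diol unit and closes the strapped macrocyclic carbonate F2. K2CO3/MeOH gives the macrocyclic triol F3, and PhB(OH)2 (MgSO4, CH2Cl2) returns 12.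

Step 3 may fail because the large, electron-rich bis-chalcone reacts slowly on the heterogeneous polypeptide, and the electron-rich epoxides are labile. The fallback sets out from 6 and comes back at 8, skipping 7. 1,2-Reduction of both enones with catecholborane and (S)-Me-CBS oxazaborolidine (toluene, −78 °C, the ortho-alkoxyaryl acting as the large group) gives the bis-(R)-allylic alcohol F4. Sharpless asymmetric epoxidation (Ti(OiPr)4, L-(+)-diisopropyl tartrate, t-BuOOH, 4 Å sieves, CH2Cl2, −20 °C) is matched with this carbinol configuration and touches only the allylic-alcohol double bonds. It delivers the anti epoxy alcohol 8 directly.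

Step 6 may fail through hydrogenolytic loss of the activated benzylic 4-OH, or through decomposition of the free polyphenol. The fallback sets out from 12 and comes back at 13. Reductive cleavage is replaced by Lewis-acid debenzylation with a cation scavenger: BCl3 (12 equiv), pentamethylbenzene (20 equiv), CH2Cl2, −78 °C, then MeOH–H2O. The cyclic borate on O3/O4 stays closed during the reaction, so C4–O can only return on the β face, and all benzylic cations end on the scavenger. New compounds on this way: none F0.

**Further compounds**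
F1 | step 5 | mono-3,4-cyclic carbonate of 10 | c1c(COc2ccc3c(c2)O[C@H](c2ccc(OCc4ccccc4)c(OCc4ccccc4)c2)[C@@H](O)[C@H]3O)cccc1COc1ccc2c(c1)O[C@H](c1ccc(OCc3ccccc3)c(OCc3ccccc3)c1)[C@H]3OC(=O)O[C@H]32
F2 | step 5 | strapped macrocyclic (4α→6) dimer, lower 3,4-cis-diol as cyclic carbonate | C9Oc1ccc2c(c1)O[C@H](c1ccc(OCc3ccccc3)c(OCc3ccccc3)c1)[C@@H](O)[C@@H]2c1cc2c(cc1OCc1cccc9c1)O[C@H](c1ccc(OCc3ccccc3)c(OCc3ccccc3)c1)[C@H]3OC(=O)O[C@H]32
F3 | step 5 | strapped macrocyclic (4α→6) dimer with free upper 3-OH and free lower 3,4-cis-diol | C9Oc1ccc2c(c1)O[C@H](c1ccc(OCc3ccccc3)c(OCc3ccccc3)c1)[C@@H](O)[C@@H]2c1cc2c(cc1OCc1cccc9c1)O[C@H](c1ccc(OCc3ccccc3)c(OCc3ccccc3)c1)[C@@H](O)[C@H]2O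
F4 | step 3 | strapped bis[(1R,2E)-1,3-diarylprop-2-en-1-ol], 2′-O-allyl | C=CCOc1cc(OCc2cccc(COc3ccc([C@H](O)/C=C/c4ccc(OCc5ccccc5)c(OCc5ccccc5)c4)c(OCC=C)c3)c2)ccc1[C@H](O)/C=C/c1ccc(OCc2ccccc2)c(OCc2ccccc2)c1
F0 | step 6 | none | none
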